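**Retrosynthetic overview**
1. The target comes from its phenolic acetate by methanolysis; the 9β-carbinol comes from Luche reduction of the α-methylidene ketone, which comes from closing the seven-membered ring last (C8–C9) by an intramolecular Nozaki–Hiyama–Kishi reaction of a 2-bromoalkene aldehyde.
2. Key disconnection C6–C7: intermolecular Barbier-type carbonyl allylation of a cyclopentane β-hydroxy aldehyde with 2,3-dibromopropene/In, chelation-controlled, sets C6.
3. The aldehyde comes from a 2-vinylcyclopentanone: isopropyl organocerium addition anti to the vinyl group sets C4, then ozonolysis.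
4. The cyclopentane comes from (R)-4-silyloxy-2-methylcyclopentenone: vinyl cuprate addition anti to the silyloxy group sets C5, enolate alkylation anti to vinyl sets quaternary C1; the former enone oxygen (C2) is removed by Barton–McCombie deoxygenation.
5. Ring order: the five-membered ring is present from the commercial enone; the seven-membered ring is formed last.

Assumption: labels C1–C15 are daucane locants of the target (C1 quaternary methyl carbon, C4 isopropyl carbinol, C5 ring-fusion CH, C6 ester carbinol, C8 methylidene carbon, C9 allylic carbinol, C10 ring CH2); β means the face of the C1 methyl, α the opposite face; TBS = tert-butyldimethylsilyl, TBDPS = tert-butyldiphenylsilyl, TMS = trimethylsilyl.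

**Route**

Step 1
Reactants: 1 (R)-4-[(tert-butyldimethylsilyl)oxy]cyclopent-2-en-1-one
Product: 2 (R)-4-[(tert-butyldimethylsilyl)oxy]-2-iodocyclopent-2-en-1-one
Conditions: I2, pyridine, CH2Cl2, 0 °C to rt
Reagents that add atoms: iodine, II
Why: Johnson α-iodination of an enone (pyridine addition, iodination, elimination) is standard for this silyloxy enone and does not touch the C4 stereocentre.

Step 2
Reactants: 2 (R)-4-[(tert-butyldimethylsilyl)oxy]-2-iodocyclopent-2-en-1-one; 3 methylboronic acid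
Product: 4 (R)-4-[(tert-butyldimethylsilyl)oxy]-2-methylcyclopent-2-en-1-one
Conditions: PdCl2(PhCN)2 (5 mol%), AsPh3, Ag2O, THF/H2O, rt
Reagents that add atoms: none
Why: Suzuki–Miyaura coupling of an α-iodoenone promoted by Ag2O runs at room temperature, mild enough to avoid β-elimination of the silyloxy group.

Step 3
Reactants: 4 (R)-4-[(tert-butyldimethylsilyl)oxy]-2-methylcyclopent-2-en-1-one; 5 vinylmagnesium bromide
Product: 7 tert-butyl(dimethyl){[(1R,2R)-3-methyl-4-[(trimethylsilyl)oxy]-2-vinylcyclopent-3-en-1-yl]oxy}silane, via bromomagnesium enolate 6 (not isolated)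
Conditions: CuI (10 mol%), LiCl, TMSCl, THF, −78 °C; Et3N quench
Reagents that add atoms: chlorotrimethylsilane, C[Si](C)(C)Cl
Why: Copper-catalysed conjugate addition of the vinyl Grignard reagent occurs anti to the C4 silyloxy group (the prostaglandin precedent), setting C5 with vinyl β, and in situ O-silylation traps the enolate regiospecifically before it can equilibrate and expel silanolate.

Step 4
Reactants: 7 tert-butyl(dimethyl){[(1R,2R)-3-methyl-4-[(trimethylsilyl)oxy]-2-vinylcyclopent-3-en-1-yl]oxy}silane; 8 tert-butyl bromoacetate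
Product: 10 tert-butyl 2-[(1R,2R,3R)-3-[(tert-butyldimethylsilyl)oxy]-1-methyl-5-oxo-2-vinylcyclopentyl]acetate, via lithium enolate 9 (not isolated)
Conditions: MeLi, THF, 0 °C; then DMPU, 8, −78 to −30 °C
Reagents that add atoms: none
Why: Regiospecific lithium enolate generation from the silyl enol ether followed by SN2 alkylation with the reactive α-bromo ester occurs anti to the adjacent vinyl group, creating quaternary C1 with the methyl cis and the C10 chain trans to the C5 substituent (the three-component prostaglandin pattern).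

Step 5
Reactants: 10 tert-butyl 2-[(1R,2R,3R)-3-[(tert-butyldimethylsilyl)oxy]-1-methyl-5-oxo-2-vinylcyclopentyl]acetate
Product: 11 2-[(1R,2R,3R,5RS)-3-[(tert-butyldimethylsilyl)oxy]-5-hydroxy-1-methyl-2-vinylcyclopentyl]ethan-1-ol (C2 epimers)
Conditions: LiAlH4, THF, 0 °C to rt
Reagents that add atoms: none
Why: Hydride reduction converts ketone and tert-butyl ester to the diol in one operation, and the configuration of the new C2 carbinol is irrelevant because this oxygen is removed in step 8.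

Step 6
Reactants: 11 2-[(1R,2R,3R,5RS)-3-[(tert-butyldimethylsilyl)oxy]-5-hydroxy-1-methyl-2-vinylcyclopentyl]ethan-1-ol
Product: 12 (1RS,2R,3R,4R)-4-[(tert-butyldimethylsilyl)oxy]-2-{2-[(tert-butyldiphenylsilyl)oxy]ethyl}-2-methyl-3-vinylcyclopentan-1-ol
Conditions: TBDPSCl, imidazole, CH2Cl2, 0 °C
Reagents that add atoms: tert-butyl(chloro)diphenylsilane, CC(C)(C)[Si](Cl)(c1ccccc1)c1ccccc1
Why: Silylation with the bulky chlorosilane is selective for the primary hydroxyl over the neopentyl-type secondary one.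

Step 7
Reactants: 12 (1RS,2R,3R,4R)-4-[(tert-butyldimethylsilyl)oxy]-2-{2-[(tert-butyldiphenylsilyl)oxy]ethyl}-2-methyl-3-vinylcyclopentan-1-ol
Product: 13 O-[(1RS,2R,3R,4R)-4-[(tert-butyldimethylsilyl)oxy]-2-{2-[(tert-butyldiphenylsilyl)oxy]ethyl}-2-methyl-3-vinylcyclopentyl] O-phenyl carbonothioate
Conditions: PhOC(S)Cl, pyridine, DMAP (cat.), CH2Cl2, rt
Reagents that add atoms: O-phenyl chlorothionoformate, S=C(Cl)Oc1ccccc1
Why: Thioacylation under neutral amine conditions (Robins variant) avoids a metal alkoxide and hence silyl migration between the 1,3-related oxygens.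

Step 8
Reactants: 13 O-[(1RS,2R,3R,4R)-4-[(tert-butyldimethylsilyl)oxy]-2-{2-[(tert-butyldiphenylsilyl)oxy]ethyl}-2-methyl-3-vinylcyclopentyl] O-phenyl carbonothioate
Product: 14 tert-butyl{[(1R,2R,3R)-3-{2-[(tert-butyldiphenylsilyl)oxy]ethyl}-3-methyl-2-vinylcyclopentyl]oxy}dimethylsilane
Conditions: Bu3SnH, AIBN (cat.), toluene, 100 °C
Reagents that add atoms: none
Why: Barton–McCombie radical deoxygenation turns C2 into CH2, and the secondary radical is simply reduced because only small-ring or endo closures onto the vinyl group are available.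

Step 9
Reactants: 14 tert-butyl{[(1R,2R,3R)-3-{2-[(tert-butyldiphenylsilyl)oxy]ethyl}-3-methyl-2-vinylcyclopentyl]oxy}dimethylsilane
Product: 15 (1R,2R,3R)-3-{2-[(tert-butyldiphenylsilyl)oxy]ethyl}-3-methyl-2-vinylcyclopentan-1-ol
Conditions: camphorsulfonic acid (0.2 equiv), MeOH/CH2Cl2, rt
Reagents that add atoms: none
Why: Acid-catalysed methanolysis cleaves the secondary TBS ether while the far more acid-stable primary TBDPS ether survives.

Step 10
Reactants: 15 (1R,2R,3R)-3-{2-[(tert-butyldiphenylsilyl)oxy]ethyl}-3-methyl-2-vinylcyclopentan-1-ol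
Product: 16 (2R,3R)-3-{2-[(tert-butyldiphenylsilyl)oxy]ethyl}-3-methyl-2-vinylcyclopentan-1-one
Conditions: Dess–Martin periodinane, NaHCO3, CH2Cl2, 0 °C
Reagents that add atoms: none
Why: Buffered Dess–Martin oxidation gives the β,γ-unsaturated ketone without epimerising C5 or moving the alkene into conjugation.

Step 11
Reactants: 16 (2R,3R)-3-{2-[(tert-butyldiphenylsilyl)oxy]ethyl}-3-methyl-2-vinylcyclopentan-1-one; 17 isopropylmagnesium chloride
Product: 18 (1R,2R,3R)-3-{2-[(tert-butyldiphenylsilyl)oxy]ethyl}-3-methyl-1-(propan-2-yl)-2-vinylcyclopentan-1-ol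
Conditions: CeCl3 (anhydrous, 2 equiv), THF, −78 °C
Reagents that add atoms: none
Why: The weakly basic organocerium reagent (Imamoto conditions) adds 1,2 without enolisation or reduction and attacks the cyclopentanone anti to the adjacent β-vinyl group, giving the 4β-hydroxyl and 4α-isopropyl group.

Step 12
Reactants: 18 (1R,2R,3R)-3-{2-[(tert-butyldiphenylsilyl)oxy]ethyl}-3-methyl-1-(propan-2-yl)-2-vinylcyclopentan-1-ol
Product: 19 (1R,2R,5R)-2-{2-[(tert-butyldiphenylsilyl)oxy]ethyl}-5-hydroxy-2-methyl-5-(propan-2-yl)cyclopentane-1-carbaldehyde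
Conditions: O3, CH2Cl2, −78 °C; then PPh3
Reagents that add atoms: ozone, O=[O+][O-]
Why: Ozonolysis with reductive work-up cleaves the only alkene to the C6 aldehyde under neutral conditions that neither epimerise C5 nor trigger retro-aldol cleavage.

Step 13
Reactants: 19 (1R,2R,5R)-2-{2-[(tert-butyldiphenylsilyl)oxy]ethyl}-5-hydroxy-2-methyl-5-(propan-2-yl)cyclopentane-1-carbaldehyde; 20 2,3-dibromoprop-1-ene
Product: 21 (1R,2S,3R)-2-[(1S)-3-bromo-1-hydroxybut-3-en-1-yl]-3-{2-[(tert-butyldiphenylsilyl)oxy]ethyl}-3-methyl-1-(propan-2-yl)cyclopentan-1-ol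
Conditions: In powder, THF/H2O (3:1), rt
Reagents that add atoms: none
Why: Indium-mediated Barbier-type carbonyl allylation tolerates the free tertiary hydroxyl, which chelates the aldehyde oxygen so that the 2-bromoallyl group attacks the carbonyl face flanked by H5 and not the one flanked by quaternary C1, giving the 1,3-anti (6S) carbinol and forming the C6–C7 bond.

Step 14
Reactants: 21 (1R,2S,3R)-2-[(1S)-3-bromo-1-hydroxybut-3-en-1-yl]-3-{2-[(tert-butyldiphenylsilyl)oxy]ethyl}-3-methyl-1-(propan-2-yl)cyclopentan-1-ol; 22 4-(acetyloxy)benzoyl chloride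
Product: 23 (1S)-3-bromo-1-[(1S,2R,5R)-2-{2-[(tert-butyldiphenylsilyl)oxy]ethyl}-5-hydroxy-2-methyl-5-(propan-2-yl)cyclopentyl]but-3-en-1-yl 4-(acetyloxy)benzoate
Conditions: pyridine, DMAP (cat.), CH2Cl2, 0 °C to rt
Reagents that add atoms: none
Why: DMAP-catalysed acylation takes place only at the secondary C6 hydroxyl because the tertiary C4 hydroxyl is inert, and the aroyl group of the target then serves as the C6 protecting group.

Step 15
Reactants: 23 (1S)-3-bromo-1-[(1S,2R,5R)-2-{2-[(tert-butyldiphenylsilyl)oxy]ethyl}-5-hydroxy-2-methyl-5-(propan-2-yl)cyclopentyl]but-3-en-1-yl 4-(acetyloxy)benzoate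
Product: 24 (1S)-3-bromo-1-[(1S,2R,5R)-2-hydroxy-5-(2-hydroxyethyl)-5-methyl-2-(propan-2-yl)cyclopentyl]but-3-en-1-yl 4-(acetyloxy)benzoate
Conditions: HF·pyridine, pyridine, THF, 0 °C to rt
Reagents that add atoms: none
Why: Buffered acidic fluoride removes the silyl ether without touching either ester, which basic fluoride could cleave.

Step 16
Reactants: 24 (1S)-3-bromo-1-[(1S,2R,5R)-2-hydroxy-5-(2-hydroxyethyl)-5-methyl-2-(propan-2-yl)cyclopentyl]but-3-en-1-yl 4-(acetyloxy)benzoate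
Product: 25 (1S)-3-bromo-1-[(1S,2R,5R)-2-hydroxy-5-methyl-5-(2-oxoethyl)-2-(propan-2-yl)cyclopentyl]but-3-en-1-yl 4-(acetyloxy)benzoate
Conditions: Dess–Martin periodinane, NaHCO3, CH2Cl2, 0 °C to rt
Reagents that add atoms: none
Why: Dess–Martin oxidation converts the only oxidisable alcohol (primary) to the C9 aldehyde, which cannot form a lactol because the C4 hydroxyl and the C10 chain lie on opposite ring faces.

Step 17
Reactants: 25 (1S)-3-bromo-1-[(1S,2R,5R)-2-hydroxy-5-methyl-5-(2-oxoethyl)-2-(propan-2-yl)cyclopentyl]but-3-en-1-yl 4-(acetyloxy)benzoate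
Product: 26 (3R,3aS,4S,7RS,8aR)-3,7-dihydroxy-8a-methyl-6-methylidene-3-(propan-2-yl)decahydroazulen-4-yl 4-(acetyloxy)benzoate (C9 epimers)
Conditions: CrCl2 (8 equiv), NiCl2 (2 mol%), degassed DMSO, 0.005 M, rt
Reagents that add atoms: none
Why: The Nozaki–Hiyama–Kishi reaction turns the 2-bromoalkene into an alkenylchromium species that adds chemoselectively to the aldehyde, closing the trans-fused seven-membered ring (C8–C9) and delivering the methylidene carbinol directly, while esters and the free tertiary alcohol are tolerated and the C9 epimers converge in steps 18 and 19.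

Step 18
Reactants: 26 (3R,3aS,4S,7RS,8aR)-3,7-dihydroxy-8a-methyl-6-methylidene-3-(propan-2-yl)decahydroazulen-4-yl 4-(acetyloxy)benzoate
Product: 27 (3R,3aS,4S,8aR)-3-hydroxy-8a-methyl-6-methylidene-7-oxo-3-(propan-2-yl)decahydroazulen-4-yl 4-(acetyloxy)benzoate
Conditions: Dess–Martin periodinane, NaHCO3, CH2Cl2, 0 °C
Reagents that add atoms: none
Why: Buffered Dess–Martin oxidation of the allylic alcohol mixture gives a single α-methylidene ketone without isomerising the exocyclic alkene.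

Step 19
Reactants: 27 (3R,3aS,4S,8aR)-3-hydroxy-8a-methyl-6-methylidene-7-oxo-3-(propan-2-yl)decahydroazulen-4-yl 4-(acetyloxy)benzoate
Product: 28 (3R,3aS,4S,7R,8aR)-3,7-dihydroxy-8a-methyl-6-methylidene-3-(propan-2-yl)decahydroazulen-4-yl 4-(acetyloxy)benzoate
Conditions: NaBH4, CeCl3·7H2O, MeOH, −78 °C
Reagents that add atoms: none
Why: Luche 1,2-reduction delivers hydride to the C9 ketone from the α face, anti to the axial C1 methyl that is 1,3-related to C9 (the bias that makes 2-oxo steroids give 2β-alcohols), so the 9β (7R) alcohol cis to the angular methyl is formed.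

Step 20
Reactants: 28 (3R,3aS,4S,7R,8aR)-3,7-dihydroxy-8a-methyl-6-methylidene-3-(propan-2-yl)decahydroazulen-4-yl 4-(acetyloxy)benzoate
Product: 29 (3R,3aS,4S,7R,8aR)-3,7-dihydroxy-8a-methyl-6-methylidene-3-(propan-2-yl)decahydroazulen-4-yl 4-hydroxybenzoate
Conditions: K2CO3 (0.2 equiv), MeOH, 0 °C
Reagents that add atoms: none
Why: Base-catalysed transesterification cleaves the activated phenolic acetate much faster than the hindered secondary benzoate, releasing the target.

**Compound list**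
1 | (R)-4-[(tert-butyldimethylsilyl)oxy]cyclopent-2-en-1-one | O=C1C=C[C@H](O[Si](C)(C)C(C)(C)C)C1 | starting material
2 | (R)-4-[(tert-butyldimethylsilyl)oxy]-2-iodocyclopent-2-en-1-one | O=C1C(I)=C[C@H](O[Si](C)(C)C(C)(C)C)C1 | intermediate
3 | methylboronic acid | CB(O)O | starting material
4 | (R)-4-[(tert-butyldimethylsilyl)oxy]-2-methylcyclopent-2-en-1-one | O=C1C(C)=C[C@H](O[Si](C)(C)C(C)(C)C)C1 | intermediate
5 | vinylmagnesium bromide | C=C[Mg]Br | starting material
6 | bromomagnesium (3R,4R)-4-[(tert-butyldimethylsilyl)oxy]-2-methyl-3-vinylcyclopent-1-en-1-olate (not isolated) | C=C[C@@H]1C(C)=C(O[Mg]Br)C[C@H]1O[Si](C)(C)C(C)(C)C | intermediate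
7 | tert-butyl(dimethyl){[(1R,2R)-3-methyl-4-[(trimethylsilyl)oxy]-2-vinylcyclopent-3-en-1-yl]oxy}silane | C=C[C@@H]1C(C)=C(O[Si](C)(C)C)C[C@H]1O[Si](C)(C)C(C)(C)C | intermediate
8 | tert-butyl bromoacetate | BrCC(=O)OC(C)(C)C | starting material
9 | lithium (3R,4R)-4-[(tert-butyldimethylsilyl)oxy]-2-methyl-3-vinylcyclopent-1-en-1-olate (not isolated) | C=C[C@@H]1C(C)=C(O[Li])C[C@H]1O[Si](C)(C)C(C)(C)C | intermediate
10 | tert-butyl 2-[(1R,2R,3R)-3-[(tert-butyldimethylsilyl)oxy]-1-methyl-5-oxo-2-vinylcyclopentyl]acetate | C=C[C@@H]1[C@](C)(C(=O)C[C@H]1O[Si](C)(C)C(C)(C)C)CC(=O)OC(C)(C)C | intermediate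
11 | 2-[(1R,2R,3R,5RS)-3-[(tert-butyldimethylsilyl)oxy]-5-hydroxy-1-methyl-2-vinylcyclopentyl]ethan-1-ol (C2 epimers) | C=C[C@@H]1[C@](C)(C(O)C[C@H]1O[Si](C)(C)C(C)(C)C)CCO | intermediate
12 | (1RS,2R,3R,4R)-4-[(tert-butyldimethylsilyl)oxy]-2-{2-[(tert-butyldiphenylsilyl)oxy]ethyl}-2-methyl-3-vinylcyclopentan-1-ol | C=C[C@@H]1[C@](C)(C(O)C[C@H]1O[Si](C)(C)C(C)(C)C)CCO[Si](c2ccccc2)(c2ccccc2)C(C)(C)C | intermediate
13 | O-[(1RS,2R,3R,4R)-4-[(tert-butyldimethylsilyl)oxy]-2-{2-[(tert-butyldiphenylsilyl)oxy]ethyl}-2-methyl-3-vinylcyclopentyl] O-phenyl carbonothioate | C=C[C@@H]1[C@](C)(C(OC(=S)Oc2ccccc2)C[C@H]1O[Si](C)(C)C(C)(C)C)CCO[Si](c2ccccc2)(c2ccccc2)C(C)(C)C | intermediate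
14 | tert-butyl{[(1R,2R,3R)-3-{2-[(tert-butyldiphenylsilyl)oxy]ethyl}-3-methyl-2-vinylcyclopentyl]oxy}dimethylsilane | C=C[C@@H]1[C@](C)(CC[C@H]1O[Si](C)(C)C(C)(C)C)CCO[Si](c2ccccc2)(c2ccccc2)C(C)(C)C | intermediate
15 | (1R,2R,3R)-3-{2-[(tert-butyldiphenylsilyl)oxy]ethyl}-3-methyl-2-vinylcyclopentan-1-ol | C=C[C@@H]1[C@](C)(CC[C@H]1O)CCO[Si](c2ccccc2)(c2ccccc2)C(C)(C)C | intermediate
16 | (2R,3R)-3-{2-[(tert-butyldiphenylsilyl)oxy]ethyl}-3-methyl-2-vinylcyclopentan-1-one | C=C[C@@H]1[C@](C)(CCC1=O)CCO[Si](c2ccccc2)(c2ccccc2)C(C)(C)C | intermediate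
17 | isopropylmagnesium chloride | CC(C)[Mg]Cl | starting material
18 | (1R,2R,3R)-3-{2-[(tert-butyldiphenylsilyl)oxy]ethyl}-3-methyl-1-(propan-2-yl)-2-vinylcyclopentan-1-ol | C=C[C@@H]1[C@](C)(CC[C@@]1(O)C(C)C)CCO[Si](c2ccccc2)(c2ccccc2)C(C)(C)C | intermediate
19 | (1R,2R,5R)-2-{2-[(tert-butyldiphenylsilyl)oxy]ethyl}-5-hydroxy-2-methyl-5-(propan-2-yl)cyclopentane-1-carbaldehyde | O=C[C@@H]1[C@](C)(CC[C@@]1(O)C(C)C)CCO[Si](c2ccccc2)(c2ccccc2)C(C)(C)C | intermediate
20 | 2,3-dibromoprop-1-ene | C=C(Br)CBr | starting material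
21 | (1R,2S,3R)-2-[(1S)-3-bromo-1-hydroxybut-3-en-1-yl]-3-{2-[(tert-butyldiphenylsilyl)oxy]ethyl}-3-methyl-1-(propan-2-yl)cyclopentan-1-ol | C=C(Br)C[C@H](O)[C@@H]1[C@](C)(CC[C@@]1(O)C(C)C)CCO[Si](c2ccccc2)(c2ccccc2)C(C)(C)C | intermediate
22 | 4-(acetyloxy)benzoyl chloride | CC(=O)Oc1ccc(cc1)C(Cl)=O | starting material
23 | (1S)-3-bromo-1-[(1S,2R,5R)-2-{2-[(tert-butyldiphenylsilyl)oxy]ethyl}-5-hydroxy-2-methyl-5-(propan-2-yl)cyclopentyl]but-3-en-1-yl 4-(acetyloxy)benzoate | C=C(Br)C[C@H](OC(=O)c2ccc(OC(C)=O)cc2)[C@@H]1[C@](C)(CC[C@@]1(O)C(C)C)CCO[Si](c3ccccc3)(c3ccccc3)C(C)(C)C | intermediate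
24 | (1S)-3-bromo-1-[(1S,2R,5R)-2-hydroxy-5-(2-hydroxyethyl)-5-methyl-2-(propan-2-yl)cyclopentyl]but-3-en-1-yl 4-(acetyloxy)benzoate | C=C(Br)C[C@H](OC(=O)c2ccc(OC(C)=O)cc2)[C@@H]1[C@](C)(CC[C@@]1(O)C(C)C)CCO | intermediate
25 | (1S)-3-bromo-1-[(1S,2R,5R)-2-hydroxy-5-methyl-5-(2-oxoethyl)-2-(propan-2-yl)cyclopentyl]but-3-en-1-yl 4-(acetyloxy)benzoate | C=C(Br)C[C@H](OC(=O)c2ccc(OC(C)=O)cc2)[C@@H]1[C@](C)(CC[C@@]1(O)C(C)C)CC=O | intermediate
26 | (3R,3aS,4S,7RS,8aR)-3,7-dihydroxy-8a-methyl-6-methylidene-3-(propan-2-yl)decahydroazulen-4-yl 4-(acetyloxy)benzoate (C9 epimers) | C=C1C[C@H](OC(=O)c2ccc(OC(C)=O)cc2)[C@@H]2[C@](C)(CC[C@@]2(O)C(C)C)CC1O | intermediate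
27 | (3R,3aS,4S,8aR)-3-hydroxy-8a-methyl-6-methylidene-7-oxo-3-(propan-2-yl)decahydroazulen-4-yl 4-(acetyloxy)benzoate | C=C1C[C@H](OC(=O)c2ccc(OC(C)=O)cc2)[C@@H]2[C@](C)(CC[C@@]2(O)C(C)C)CC1=O | intermediate
28 | (3R,3aS,4S,7R,8aR)-3,7-dihydroxy-8a-methyl-6-methylidene-3-(propan-2-yl)decahydroazulen-4-yl 4-(acetyloxy)benzoate | C=C1C[C@H](OC(=O)c2ccc(OC(C)=O)cc2)[C@@H]2[C@](C)(CC[C@@]2(O)C(C)C)C[C@H]1O | intermediate
29 | (3R,3aS,4S,7R,8aR)-3,7-dihydroxy-8a-methyl-6-methylidene-3-(propan-2-yl)decahydroazulen-4-yl 4-hydroxybenzoate | C=C1C[C@H](OC(=O)c2ccc(O)cc2)[C@@H]2[C@](C)(CC[C@@]2(O)C(C)C)C[C@H]1O | target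

**Step count and risks**
Total steps: 20. Longest linear sequence: 20 steps (1 to 29); compounds 3, 5, 8, 17, 20 and 22 are bought.

Three steps most likely to fail:

Step 4 (quaternising alkylation). The basic enolate can exchange protons with product 10, whose β-silyloxy ketone then eliminates, and C-alkylation next to the vinyl-bearing carbon is slow. Fallback: set out from 7 and avoid any basic enolate by a Lewis-acid alkylation of the silyl enol ether with methyl chloro(phenylsulfanyl)acetate and catalytic ZnBr2 in CH2Cl2. This enters anti to the vinyl group and gives methyl 2-[(1R,2R,3R)-3-[(tert-butyldimethylsilyl)oxy]-1-methyl-5-oxo-2-vinylcyclopentyl]-2-(phenylsulfanyl)acetate F1 (epimers at the sulfur-bearing carbon). Radical desulfurisation with Bu3SnH and AIBN gives methyl 2-[(1R,2R,3R)-3-[(tert-butyldimethylsilyl)oxy]-1-methyl-5-oxo-2-vinylcyclopentyl]acetate F2. LiAlH4 reduction as in step 5 brings the material back to the route at 11.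

Step 13 (key allylation). The aldehyde is flanked by two fully substituted carbons, and the C6 configuration rests on chelation by the free tertiary hydroxyl. Fallback: set out from 19 and switch from substrate control to reagent control. Cap the tertiary hydroxyl with TMSOTf and 2,6-lutidine to give (1R,2R,5R)-2-{2-[(tert-butyldiphenylsilyl)oxy]ethyl}-2-methyl-5-(propan-2-yl)-5-[(trimethylsilyl)oxy]cyclopentane-1-carbaldehyde F3. Allylborate it with the Corey chiral 2-bromoallyl diazaborolidine (from the bis-tosylamide of 1,2-diphenylethane-1,2-diamine, BBr3 and tributyl(2-bromoallyl)stannane, using the antipode found by screening to give 6S) to obtain (1S)-3-bromo-1-[(1S,2R,5R)-2-{2-[(tert-butyldiphenylsilyl)oxy]ethyl}-2-methyl-5-(propan-2-yl)-5-[(trimethylsilyl)oxy]cyclopentyl]but-3-en-1-ol F4. Methanolysis of the trimethylsilyl ether with citric acid returns to the route at 21.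

Step 19 (C9 configuration). The facial preference of the flexible seven-membered ketone is argued by analogy and could be low or reversed. Fallback: set out from 27; if reduction gives mainly (3R,3aS,4S,7S,8aR)-3,7-dihydroxy-8a-methyl-6-methylidene-3-(propan-2-yl)decahydroazulen-4-yl 4-(acetyloxy)benzoate F5, invert C9 by a Mitsunobu reaction with chloroacetic acid, PPh3 and diisopropyl azodicarboxylate. This gives (3R,3aS,4S,7R,8aR)-7-[(chloroacetyl)oxy]-3-hydroxy-8a-methyl-6-methylidene-3-(propan-2-yl)decahydroazulen-4-yl 4-(acetyloxy)benzoate F6. Remove the chloroacetate selectively with thiourea and NaHCO3 in ethanol, which leaves the other two esters intact and rejoins the route at 28.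

**Further compounds**
F1 | step 4 | methyl 2-[(1R,2R,3R)-3-[(tert-butyldimethylsilyl)oxy]-1-methyl-5-oxo-2-vinylcyclopentyl]-2-(phenylsulfanyl)acetate | C=C[C@@H]1[C@](C)(C(=O)C[C@H]1O[Si](C)(C)C(C)(C)C)C(Sc2ccccc2)C(=O)OC
F2 | step 4 | methyl 2-[(1R,2R,3R)-3-[(tert-butyldimethylsilyl)oxy]-1-methyl-5-oxo-2-vinylcyclopentyl]acetate | C=C[C@@H]1[C@](C)(C(=O)C[C@H]1O[Si](C)(C)C(C)(C)C)CC(=O)OC
F3 | step 13 | (1R,2R,5R)-2-{2-[(tert-butyldiphenylsilyl)oxy]ethyl}-2-methyl-5-(propan-2-yl)-5-[(trimethylsilyl)oxy]cyclopentane-1-carbaldehyde | O=C[C@@H]1[C@](C)(CC[C@@]1(O[Si](C)(C)C)C(C)C)CCO[Si](c2ccccc2)(c2ccccc2)C(C)(C)C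
F4 | step 13 | (1S)-3-bromo-1-[(1S,2R,5R)-2-{2-[(tert-butyldiphenylsilyl)oxy]ethyl}-2-methyl-5-(propan-2-yl)-5-[(trimethylsilyl)oxy]cyclopentyl]but-3-en-1-ol | C=C(Br)C[C@H](O)[C@@H]1[C@](C)(CC[C@@]1(O[Si](C)(C)C)C(C)C)CCO[Si](c2ccccc2)(c2ccccc2)C(C)(C)C
F5 | step 19 | (3R,3aS,4S,7S,8aR)-3,7-dihydroxy-8a-methyl-6-methylidene-3-(propan-2-yl)decahydroazulen-4-yl 4-(acetyloxy)benzoate | C=C1C[C@H](OC(=O)c2ccc(OC(C)=O)cc2)[C@@H]2[C@](C)(CC[C@@]2(O)C(C)C)C[C@@H]1O
F6 | step 19 | (3R,3aS,4S,7R,8aR)-7-[(chloroacetyl)oxy]-3-hydroxy-8a-methyl-6-methylidene-3-(propan-2-yl)decahydroazulen-4-yl 4-(acetyloxy)benzoate | C=C1C[C@H](OC(=O)c2ccc(OC(C)=O)cc2)[C@@H]2[C@](C)(CC[C@@]2(O)C(C)C)C[C@H]1OC(=O)CCl
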